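**Retrosynthetic overview**

1. Target ⇐ MnO2 oxidation that forms the C15 enal and the C12 lactone together, preceded by α-methylenation of the C12 aldehyde (adds C13), C9 angeloylation and C6 acetylation ⇐ cyclohexanone 26.
2. Feature used: in the only carbocycle (cyclohexane C5–C10), C5 bears the 2-substituted propenal (C4=C3, C15) and is bonded to the oxygenated C6. The C5–C6 bond is therefore made by 6-exo addition of the C6 acyl radical of selenoester 25 to C5 of a (Z)-2-(phenylsulfonylmethyl)enoate, and loss of PhSO2• leaves C4=C3.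
3. 25 ⇐ Evans syn-aldol (C7–C8) of aldehyde 11 with imide 16, then thia-Michael/Horner–Wadsworth–Emmons olefination at C5, sulfone and selenoester formation.
4. 11 ⇐ Sharpless epoxidation of a prenyl acetate-derived (E)-allylic alcohol and invertive alkynylalane opening at C10 (sets the C9 oxygen and the C10 quaternary centre).
5. Ring order: carbocycle C5–C10 first (step 21), γ-lactone C7–C8–O–C12–C11 last (steps 29–30).

Key step: step 21

Remark: elemane numbering is used (C1=C2 vinyl, C10 quaternary with C14 methyl, C9 angelate, C8 lactone O, C7, C11=C13, C12 lactone carbonyl, C6 acetate, C5, C4=C3, C15 aldehyde); β means the ring face that carries the C14 methyl. The acetal epimers of 9 and the C12 epimers of 34 converge later and are carried as mixtures.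

**Route**

Step 1
Reactants: 1 3-methylbut-2-en-1-yl acetate (prenyl acetate)
Product: 2 (E)-4-hydroxy-3-methylbut-2-en-1-yl acetate
Conditions: SeO2 (cat.), t-BuOOH, CH2Cl2, rt
Reagents that add atoms: tert-butyl hydroperoxide, CC(C)(C)OO
Why: Selenium dioxide allylic oxidation (ene reaction then [2,3]-sigmatropic shift) attacks the methyl group trans to the CH2OAc chain of a trisubstituted alkene, so the (E)-allylic alcohol should form.

Step 2
Reactants: 2 (E)-4-hydroxy-3-methylbut-2-en-1-yl acetate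
Product: 3 (E)-4-[(tert-butyldimethylsilyl)oxy]-3-methylbut-2-en-1-yl acetate
Conditions: TBSCl, imidazole, DMF, 0 °C → rt
Reagents that add atoms: tert-butyldimethylsilyl chloride, CC(C)(C)[Si](C)(C)Cl
Why: Imidazole-promoted silylation of an unhindered primary alcohol is routine and leaves the acetate untouched.

Step 3
Reactants: 3 (E)-4-[(tert-butyldimethylsilyl)oxy]-3-methylbut-2-en-1-yl acetate
Product: 4 (E)-4-[(tert-butyldimethylsilyl)oxy]-3-methylbut-2-en-1-ol
Conditions: K2CO3 (cat.), MeOH, 0 °C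
Reagents that add atoms: none
Why: Base-catalysed transesterification removes the acetate while the silyl ether is stable to carbonate in methanol.

Step 4
Reactants: 4 (E)-4-[(tert-butyldimethylsilyl)oxy]-3-methylbut-2-en-1-ol
Product: 5 [(2R,3R)-3-{[(tert-butyldimethylsilyl)oxy]methyl}-3-methyloxiran-2-yl]methanol
Conditions: Ti(OiPr)4 (cat.), D-(−)-diethyl tartrate (cat.), t-BuOOH, 4 Å molecular sieves, CH2Cl2, −20 °C
Reagents that add atoms: tert-butyl hydroperoxide, CC(C)(C)OO
Why: Katsuki–Sharpless asymmetric epoxidation of an (E)-3,3-disubstituted allylic alcohol with the D-(−)-tartrate should give the (2R,3R)-epoxide (the mirror-image series to the (2S,3S)-epoxide that geraniol gives with the L-(+)-tartrate), which fixes the C9 configuration and places the C10–O bond for inversion.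

Step 5
Reactants: 5 [(2R,3R)-3-{[(tert-butyldimethylsilyl)oxy]methyl}-3-methyloxiran-2-yl]methanol
Product: 6 (2S,3S)-3-{[(tert-butyldimethylsilyl)oxy]methyl}-3-methyl-5-(trimethylsilyl)pent-4-yne-1,2-diol
Conditions: Me3SiC≡CH, n-BuLi, toluene, 0 °C; Et2AlCl; then 5, 0 °C → rt; aq. KNaC4H4O6 (potassium sodium tartrate)
Reagents that add atoms: diethyl[(trimethylsilyl)ethynyl]aluminium (made in the flask from trimethylsilylacetylene), CC[Al](CC)C#C[Si](C)(C)C
Why: Alkoxide-directed opening of a 2,3-epoxy alcohol by an alkynylalane occurs at the distal, more substituted carbon (C10) with inversion, so the quaternary centre forms stereospecifically while the C9 oxygen is retained.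

Step 6
Reactants: 6 (2S,3S)-3-{[(tert-butyldimethylsilyl)oxy]methyl}-3-methyl-5-(trimethylsilyl)pent-4-yne-1,2-diol
Product: 7 (2S,3S)-3-{[(tert-butyldimethylsilyl)oxy]methyl}-3-methylpent-4-yne-1,2-diol
Conditions: K2CO3, MeOH, rt
Reagents that add atoms: none
Why: Methanolysis cleaves the alkynyl C–Si bond selectively, the O-silyl ether being stable to these conditions.

Step 7
Reactants: 7 (2S,3S)-3-{[(tert-butyldimethylsilyl)oxy]methyl}-3-methylpent-4-yne-1,2-diol
Product: 8 (2S,3S)-3-{[(tert-butyldimethylsilyl)oxy]methyl}-3-methylpent-4-ene-1,2-diol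
Conditions: H2 (1 atm), Pd/CaCO3 poisoned with Pb(OAc)2, quinoline, EtOAc, rt
Reagents that add atoms: none
Why: Semihydrogenation of a terminal alkyne over poisoned palladium stops at the alkene, giving the C1=C2 vinyl group.

Step 8
Reactants: 8 (2S,3S)-3-{[(tert-butyldimethylsilyl)oxy]methyl}-3-methylpent-4-ene-1,2-diol
Product: 9 (4S)-4-[(2S)-1-[(tert-butyldimethylsilyl)oxy]-2-methylbut-3-en-2-yl]-2-(4-methoxyphenyl)-1,3-dioxolane
Conditions: 4-MeOC6H4CH(OMe)2, PPTS (cat.), CH2Cl2, rt
Reagents that add atoms: 4-methoxybenzaldehyde dimethyl acetal, COC(OC)c1ccc(OC)cc1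
Why: Acid-catalysed transacetalisation ties the 1,2-diol into a 4-methoxybenzylidene acetal under conditions that a primary silyl ether survives.

Step 9
Reactants: 9 (4S)-4-[(2S)-1-[(tert-butyldimethylsilyl)oxy]-2-methylbut-3-en-2-yl]-2-(4-methoxyphenyl)-1,3-dioxolane
Product: 10 (2S,3S)-2-[(4-methoxybenzyl)oxy]-3-{[(tert-butyldimethylsilyl)oxy]methyl}-3-methylpent-4-en-1-ol
Conditions: i-Bu2AlH, CH2Cl2, −78 → 0 °C
Reagents that add atoms: none
Why: Reductive acetal opening with the aluminium hydride proceeds by coordination to the less hindered primary oxygen, which is cleaved, so the PMB group ends on the hindered C9 oxygen and C8 is freed as the primary alcohol.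

Step 10
Reactants: 10 (2S,3S)-2-[(4-methoxybenzyl)oxy]-3-{[(tert-butyldimethylsilyl)oxy]methyl}-3-methylpent-4-en-1-ol
Product: 11 (2S,3S)-2-[(4-methoxybenzyl)oxy]-3-{[(tert-butyldimethylsilyl)oxy]methyl}-3-methylpent-4-enal
Conditions: Dess–Martin periodinane, CH2Cl2, 0 °C → rt
Reagents that add atoms: none
Why: Dess–Martin oxidation gives the α-alkoxy aldehyde without base, so C9 next to the quaternary centre should not epimerise.

Step 11
Reactants: 12 methyl 4,4-dimethoxybutanoate
Product: 13 lithium 4,4-dimethoxybutanoate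
Conditions: LiOH·H2O (1.0 equiv.), THF/H2O, rt; evaporate and dry
Reagents that add atoms: lithium hydroxide, [Li+].[OH-]
Why: Saponification under basic conditions keeps the acid-sensitive dimethyl acetal, and isolation as the lithium salt avoids the free γ-acetal acid.

Step 12
Reactants: 13 lithium 4,4-dimethoxybutanoate; 14 (R)-4-benzyl-1,3-oxazolidin-2-one
Product: 16 (R)-4-benzyl-3-(4,4-dimethoxybutanoyl)-1,3-oxazolidin-2-one, via mixed pivalic anhydride 15 (not isolated)
Conditions: t-BuCOCl, Et3N, THF, −20 °C; then 14, LiCl, −20 °C → rt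
Reagents that add atoms: none
Why: N-acylation of the oxazolidinone by a mixed pivalic anhydride with LiCl/Et3N is a mild, non-acidic acylation in which attack occurs at the less hindered carbonyl.

Step 13
Reactants: 16 (R)-4-benzyl-3-(4,4-dimethoxybutanoyl)-1,3-oxazolidin-2-one; 11 (2S,3S)-2-[(4-methoxybenzyl)oxy]-3-{[(tert-butyldimethylsilyl)oxy]methyl}-3-methylpent-4-enal
Product: 18 syn-aldol imide with C8–OH (hept-6-enoyl chain 2R,3R,4S,5S), via dibutylboron (Z)-enolate 17 (not isolated)
Conditions: n-Bu2BOTf, i-Pr2NEt, CH2Cl2, −78 → 0 °C; then 11, −78 → 0 °C; pH 7 buffer, MeOH, H2O2, 0 °C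
Reagents that add atoms: none
Why: Evans syn-aldol through the (Z)-boron enolate and a Zimmerman–Traxler chair lets the (R)-auxiliary set C7 and C8 (2,3-syn), and this is matched with the Felkin–Anh (3,4-anti) preference of the α-alkoxy aldehyde.

Step 14
Reactants: 18 syn-aldol imide with C8–OH
Product: 19 C8–OTBS imide
Conditions: TBSOTf, 2,6-lutidine, CH2Cl2, −78 °C
Reagents that add atoms: tert-butyldimethylsilyl triflate, CC(C)(C)[Si](C)(C)OS(=O)(=O)C(F)(F)F
Why: The silyl triflate silylates the hindered aldol hydroxyl at low temperature, where the dimethyl acetal should not be ionised in the presence of excess lutidine.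

Step 15
Reactants: 19 C8–OTBS imide
Product: 20 C5 primary alcohol imide
Conditions: HF·pyridine, pyridine, THF, 0 °C
Reagents that add atoms: none
Why: Buffered HF·pyridine removes a primary silyl ether much faster than the flanked secondary one at C8, and the imide and acetal tolerate it.

Step 16
Reactants: 20 C5 primary alcohol imide
Product: 21 C5 aldehyde imide
Conditions: Dess–Martin periodinane, pyridine, CH2Cl2, rt
Reagents that add atoms: none
Why: Dess–Martin oxidation of the neopentyl alcohol gives an aldehyde that cannot enolise because C10 is quaternary.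

Step 17
Reactants: 21 C5 aldehyde imide
Product: 22 (Z)-2-(phenylsulfanylmethyl)enoate imide
Conditions: PhSH, NaH, THF, 0 °C; (MeO)2P(O)C(=CH2)CO2Me, 0 °C; then 21, 0 °C → rt
Reagents that add atoms: sodium salt of methyl 2-(dimethoxyphosphoryl)-3-(phenylsulfanyl)propanoate (made in the flask from trimethyl 2-phosphonoacrylate, thiophenol and NaH), [Na+].COC(=O)[C-](CSc1ccccc1)P(=O)(OC)OC
Why: Tandem thia-Michael addition/Horner–Wadsworth–Emmons olefination gives the trisubstituted enoate with C10 trans to the ester (Z by the sequence rule), and the hindered imide should resist the small equilibrium amount of thiolate.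

Step 18
Reactants: 22 (Z)-2-(phenylsulfanylmethyl)enoate imide
Product: 23 (Z)-2-(phenylsulfanylmethyl)enoate C6 carboxylic acid
Conditions: LiOH, H2O2, THF/H2O, 0 °C; Na2SO3; NaHSO4 to pH 4 at 0 °C
Reagents that add atoms: hydrogen peroxide, OO
Why: Hydroperoxide cleaves the exocyclic imide carbonyl selectively, and at the sulfide stage the hindered trisubstituted methyl enoate is not a good acceptor for it.

Step 19
Reactants: 23 (Z)-2-(phenylsulfanylmethyl)enoate C6 carboxylic acid
Product: 24 (Z)-2-(phenylsulfonylmethyl)enoate C6 carboxylic acid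
Conditions: m-CPBA (2.2 equiv.), CH2Cl2, −20 → 0 °C
Reagents that add atoms: 3-chloroperbenzoic acid, OOC(=O)c1cccc(Cl)c1
Why: Peracid oxidation of a sulfide to the sulfone is far faster than epoxidation of the monosubstituted vinyl group or of the electron-poor enoate.

Step 20
Reactants: 24 (Z)-2-(phenylsulfonylmethyl)enoate C6 carboxylic acid
Product: 25 Se-phenyl selenoester (radical precursor)
Conditions: PhSeSePh, n-Bu3P, CH2Cl2, 0 °C → rt
Reagents that add atoms: diphenyl diselenide, c1ccc(cc1)[Se][Se]c1ccccc1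
Why: Phosphine/diselenide activation converts the acid to the selenoester under neutral conditions that spare the γ-acetal, and conjugate or SN2′ attack of phosphine or selenolate on the acceptor is blocked because C5 is neopentyl.

Step 21
Reactants: 25 Se-phenyl selenoester (radical precursor)
Product: 26 cyclohexanone with 5β-[1-(methoxycarbonyl)ethenyl] arm
Conditions: (Me3Si)3SiH, Et3B, air, benzene (0.005 M), rt, slow addition of the silane
Reagents that add atoms: none
Why: Et3B/O2 generates (Me3Si)3Si•, which abstracts PhSe from 25 to give the nucleophilic C6 acyl radical; this adds 6-exo-trig to C5, the β-carbon of the enoate, and the α-ester radical at C4 then expels PhSO2• by β-scission, which makes the closure irreversible, leaves the C4=C3 methylene and carries the chain by taking H from the silane. The closest known reaction types are acyl radical cyclisations of phenyl selenoesters onto acrylates and radical addition–fragmentation of 2-(alkoxycarbonyl)allyl sulfones. The cyclohexane C5–C10 closes through a chair-like 6-exo transition state with the C7 arm and C8–OTBS equatorial and C9–OPMB and the C14 methyl axial. The new C5 stereocentre is set by that chair, the C5=C4 acceptor lying pseudo-equatorial (5β arm), and because C5 is α to the C6 ketone it can still settle to this equatorial configuration. The step needs attack on the enoate rather than on the C1=C2 vinyl group, which polarity matching of the acyl radical with the electron-poor alkene secures, and cyclisation faster than decarbonylation or reduction, which room-temperature initiation, high dilution, slow silane addition and the gem-disubstitution at C10 secure.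

Step 22
Reactants: 26 cyclohexanone with 5β-[1-(methoxycarbonyl)ethenyl] arm
Product: 27 6β,15-diol
Conditions: i-Bu2AlH (excess), CH2Cl2, −78 → 0 °C
Reagents that add atoms: none
Why: The aluminium hydride reduces the enoate 1,2 to the allylic alcohol and the ketone from the α-face (equatorial attack), because axial approach is blocked by the syn-axial C14 methyl, so the axial 6β-alcohol should predominate.

Step 23
Reactants: 27 6β,15-diol
Product: 28 15-OTBS 6β-alcohol
Conditions: TBSCl, imidazole, CH2Cl2, 0 °C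
Reagents that add atoms: tert-butyldimethylsilyl chloride, CC(C)(C)[Si](C)(C)Cl
Why: The primary allylic hydroxyl is silylated much faster than the axial C6 hydroxyl, which is syn-axial to C14.

Step 24
Reactants: 28 15-OTBS 6β-alcohol
Product: 29 6β-acetate
Conditions: Ac2O, DMAP, Et3N, CH2Cl2, rt → 40 °C
Reagents that add atoms: acetic anhydride, CC(=O)OC(C)=O
Why: DMAP-catalysed acylation with the small acetyl group should overcome the hindrance of the axial secondary alcohol.

Step 25
Reactants: 29 6β-acetate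
Product: 30 9α-alcohol
Conditions: DDQ, CH2Cl2/pH 7 buffer, 0 °C → rt
Reagents that add atoms: none
Why: Oxidative cleavage of the PMB ether by DDQ frees only the C9 hydroxyl, while silyl ethers, acetate, acetal and alkenes are inert.

Step 26
Reactants: 30 9α-alcohol
Product: 31 9α-angelate
Conditions: angelic acid, 2,4,6-Cl3C6H2COCl, Et3N, toluene, rt; then 30, 80 °C
Reagents that add atoms: angelic 2,4,6-trichlorobenzoic anhydride (made in the flask from angelic acid), C/C=C(/C)C(=O)OC(=O)c1c(Cl)cc(Cl)cc1Cl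
Why: Yamaguchi esterification through the mixed anhydride, run without a nucleophilic catalyst, acylates hindered alcohols while keeping the (Z)-geometry of the angelate.

Step 27
Reactants: 31 9α-angelate
Product: 32 C12 aldehyde
Conditions: Et3SiOTf, 2,4,6-collidine, CH2Cl2, 0 °C; then H2O
Reagents that add atoms: water, O
Why: The silyl triflate/collidine pair converts the dimethyl acetal into a collidinium salt that water hydrolyses to the aldehyde, conditions under which silyl ethers and esters are left intact.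

Step 28
Reactants: 32 C12 aldehyde
Product: 33 2-substituted propenal at C11 (C13 methylene installed)
Conditions: 37% aq. CH2O, pyrrolidine (cat.), EtCO2H (cat.), i-PrOH, 45 °C
Reagents that add atoms: formaldehyde, C=O
Why: Amine-catalysed Mannich condensation–elimination (α-methylenation) works only through the enamine of the aldehyde, so C13 is introduced without any enolate chemistry near the acetate and angelate.

Step 29
Reactants: 33 2-substituted propenal at C11
Product: 34 α-methylene lactol with free 15-OH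
Conditions: HF·pyridine, THF, 0 °C → rt
Reagents that add atoms: none
Why: Acidic fluoride removes both silyl ethers without promoting acyl migration, and the freed 8α-hydroxyl closes onto the C12 aldehyde to give the trans-fused five-membered lactol.

Step 30
Reactants: 34 α-methylene lactol with free 15-OH
Product: 35 6β-acetoxy-9α-(angeloyloxy)-15-oxoelema-1,3,11(13)-trien-12,8α-olide (target CNP0252310.1)
Conditions: MnO2, CH2Cl2, rt
Reagents that add atoms: none
Why: MnO2 oxidises allylic alcohols selectively, so the C15 alcohol goes to the enal and the allylic lactol to the α-methylene-γ-lactone in one operation.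

**Compound list**

1 | 3-methylbut-2-en-1-yl acetate (prenyl acetate) | CC(C)=CCOC(C)=O | starting material
2 | (E)-4-hydroxy-3-methylbut-2-en-1-yl acetate | CC(=O)OC/C=C(\C)CO | intermediate
3 | (E)-4-[(tert-butyldimethylsilyl)oxy]-3-methylbut-2-en-1-yl acetate | CC(=O)OC/C=C(\C)CO[Si](C)(C)C(C)(C)C | intermediate
4 | (E)-4-[(tert-butyldimethylsilyl)oxy]-3-methylbut-2-en-1-ol | OC/C=C(\C)CO[Si](C)(C)C(C)(C)C | intermediate
5 | [(2R,3R)-3-{[(tert-butyldimethylsilyl)oxy]methyl}-3-methyloxiran-2-yl]methanol | OC[C@H]1O[C@]1(C)CO[Si](C)(C)C(C)(C)C | intermediate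
6 | (2S,3S)-3-{[(tert-butyldimethylsilyl)oxy]methyl}-3-methyl-5-(trimethylsilyl)pent-4-yne-1,2-diol | OC[C@@H](O)[C@](C)(CO[Si](C)(C)C(C)(C)C)C#C[Si](C)(C)C | intermediate
7 | (2S,3S)-3-{[(tert-butyldimethylsilyl)oxy]methyl}-3-methylpent-4-yne-1,2-diol | OC[C@@H](O)[C@](C)(CO[Si](C)(C)C(C)(C)C)C#C | intermediate
8 | (2S,3S)-3-{[(tert-butyldimethylsilyl)oxy]methyl}-3-methylpent-4-ene-1,2-diol | OC[C@@H](O)[C@](C)(CO[Si](C)(C)C(C)(C)C)C=C | intermediate
9 | (4S)-4-[(2S)-1-[(tert-butyldimethylsilyl)oxy]-2-methylbut-3-en-2-yl]-2-(4-methoxyphenyl)-1,3-dioxolane (both epimers at the acetal carbon) | COc1ccc(cc1)C1OC[C@@H](O1)[C@](C)(CO[Si](C)(C)C(C)(C)C)C=C | intermediate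
10 | (2S,3S)-2-[(4-methoxybenzyl)oxy]-3-{[(tert-butyldimethylsilyl)oxy]methyl}-3-methylpent-4-en-1-ol | OC[C@@H](OCc1ccc(OC)cc1)[C@](C)(CO[Si](C)(C)C(C)(C)C)C=C | intermediate
11 | (2S,3S)-2-[(4-methoxybenzyl)oxy]-3-{[(tert-butyldimethylsilyl)oxy]methyl}-3-methylpent-4-enal | O=C[C@@H](OCc1ccc(OC)cc1)[C@](C)(CO[Si](C)(C)C(C)(C)C)C=C | intermediate
12 | methyl 4,4-dimethoxybutanoate | COC(CCC(=O)OC)OC | starting material
13 | lithium 4,4-dimethoxybutanoate | [Li+].[O-]C(=O)CCC(OC)OC | intermediate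
14 | (R)-4-benzyl-1,3-oxazolidin-2-one | O=C1N[C@H](Cc2ccccc2)CO1 | starting material
15 | 4,4-dimethoxybutanoic pivalic anhydride (not isolated) | COC(CCC(=O)OC(=O)C(C)(C)C)OC | intermediate
16 | (R)-4-benzyl-3-(4,4-dimethoxybutanoyl)-1,3-oxazolidin-2-one | COC(CCC(=O)N1[C@H](Cc2ccccc2)COC1=O)OC | intermediate
17 | dibutylboron (Z)-enolate of 16 (not isolated) | CCCCB(CCCC)O/C(=C\CC(OC)OC)N1[C@H](Cc2ccccc2)COC1=O | intermediate
18 | (4R)-4-benzyl-3-[(2R,3R,4S,5S)-5-{[(tert-butyldimethylsilyl)oxy]methyl}-2-(2,2-dimethoxyethyl)-3-hydroxy-4-[(4-methoxybenzyl)oxy]-5-methylhept-6-enoyl]-1,3-oxazolidin-2-one | O=C(N1[C@H](Cc2ccccc2)COC1=O)[C@H](CC(OC)OC)[C@@H](O)[C@@H](OCc1ccc(OC)cc1)[C@](C)(CO[Si](C)(C)C(C)(C)C)C=C | intermediate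
19 | 3-O-tert-butyldimethylsilyl ether of 18 (C8–OTBS; chain 2R,3R,4S,5S) | O=C(N1[C@H](Cc2ccccc2)COC1=O)[C@H](CC(OC)OC)[C@@H](O[Si](C)(C)C(C)(C)C)[C@@H](OCc1ccc(OC)cc1)[C@](C)(CO[Si](C)(C)C(C)(C)C)C=C | intermediate
20 | (4R)-4-benzyl-3-[(2R,3R,4S,5S)-3-[(tert-butyldimethylsilyl)oxy]-2-(2,2-dimethoxyethyl)-5-(hydroxymethyl)-4-[(4-methoxybenzyl)oxy]-5-methylhept-6-enoyl]-1,3-oxazolidin-2-one | O=C(N1[C@H](Cc2ccccc2)COC1=O)[C@H](CC(OC)OC)[C@@H](O[Si](C)(C)C(C)(C)C)[C@@H](OCc1ccc(OC)cc1)[C@](C)(CO)C=C | intermediate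
21 | (4R)-4-benzyl-3-[(2R,3R,4S,5R)-3-[(tert-butyldimethylsilyl)oxy]-2-(2,2-dimethoxyethyl)-5-formyl-4-[(4-methoxybenzyl)oxy]-5-methylhept-6-enoyl]-1,3-oxazolidin-2-one | O=C(N1[C@H](Cc2ccccc2)COC1=O)[C@H](CC(OC)OC)[C@@H](O[Si](C)(C)C(C)(C)C)[C@@H](OCc1ccc(OC)cc1)[C@](C)(C=O)C=C | intermediate
22 | (4R)-4-benzyl-3-[(2R,3R,4S,5S,6Z)-3-[(tert-butyldimethylsilyl)oxy]-2-(2,2-dimethoxyethyl)-5-ethenyl-7-(methoxycarbonyl)-4-[(4-methoxybenzyl)oxy]-5-methyl-8-(phenylsulfanyl)oct-6-enoyl]-1,3-oxazolidin-2-one | O=C(N1[C@H](Cc2ccccc2)COC1=O)[C@H](CC(OC)OC)[C@@H](O[Si](C)(C)C(C)(C)C)[C@@H](OCc1ccc(OC)cc1)[C@](C)(/C=C(\CSc1ccccc1)C(=O)OC)C=C | intermediate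
23 | (2R,3R,4S,5S,6Z)-3-[(tert-butyldimethylsilyl)oxy]-2-(2,2-dimethoxyethyl)-5-ethenyl-7-(methoxycarbonyl)-4-[(4-methoxybenzyl)oxy]-5-methyl-8-(phenylsulfanyl)oct-6-enoic acid | OC(=O)[C@H](CC(OC)OC)[C@@H](O[Si](C)(C)C(C)(C)C)[C@@H](OCc1ccc(OC)cc1)[C@](C)(/C=C(\CSc1ccccc1)C(=O)OC)C=C | intermediate
24 | (2R,3R,4S,5S,6Z)-3-[(tert-butyldimethylsilyl)oxy]-2-(2,2-dimethoxyethyl)-5-ethenyl-7-(methoxycarbonyl)-4-[(4-methoxybenzyl)oxy]-5-methyl-8-(phenylsulfonyl)oct-6-enoic acid | OC(=O)[C@H](CC(OC)OC)[C@@H](O[Si](C)(C)C(C)(C)C)[C@@H](OCc1ccc(OC)cc1)[C@](C)(/C=C(\CS(=O)(=O)c1ccccc1)C(=O)OC)C=C | intermediate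
25 | Se-phenyl (2R,3R,4S,5S,6Z)-3-[(tert-butyldimethylsilyl)oxy]-2-(2,2-dimethoxyethyl)-5-ethenyl-7-(methoxycarbonyl)-4-[(4-methoxybenzyl)oxy]-5-methyl-8-(phenylsulfonyl)oct-6-eneselenoate | C=C[C@@](C)(/C=C(\CS(=O)(=O)c1ccccc1)C(=O)OC)[C@H](OCc1ccc(OC)cc1)[C@H](O[Si](C)(C)C(C)(C)C)[C@@H](CC(OC)OC)C(=O)[Se]c1ccccc1 | intermediate
26 | C6 cyclohexanone: 5β-[1-(methoxycarbonyl)ethenyl], 7β-(2,2-dimethoxyethyl), 8α-OTBS, 9α-OPMB, 10β-methyl, 10α-ethenyl | C=C[C@]1(C)[C@H](OCc2ccc(OC)cc2)[C@H](O[Si](C)(C)C(C)(C)C)[C@@H](CC(OC)OC)C(=O)[C@H]1C(=C)C(=O)OC | intermediate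
27 | 6β,15-diol: 6β-hydroxy, 5β-[1-(hydroxymethyl)ethenyl], other groups as in 26 | C=C[C@]1(C)[C@H](OCc2ccc(OC)cc2)[C@H](O[Si](C)(C)C(C)(C)C)[C@@H](CC(OC)OC)[C@@H](O)[C@H]1C(=C)CO | intermediate
28 | 15-O-tert-butyldimethylsilyl ether of 27 (6β-OH free) | C=C[C@]1(C)[C@H](OCc2ccc(OC)cc2)[C@H](O[Si](C)(C)C(C)(C)C)[C@@H](CC(OC)OC)[C@@H](O)[C@H]1C(=C)CO[Si](C)(C)C(C)(C)C | intermediate
29 | 6β-acetate of 28 | C=C[C@]1(C)[C@H](OCc2ccc(OC)cc2)[C@H](O[Si](C)(C)C(C)(C)C)[C@@H](CC(OC)OC)[C@@H](OC(C)=O)[C@H]1C(=C)CO[Si](C)(C)C(C)(C)C | intermediate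
30 | 9α-alcohol (PMB removed from 29) | C=C[C@]1(C)[C@H](O)[C@H](O[Si](C)(C)C(C)(C)C)[C@@H](CC(OC)OC)[C@@H](OC(C)=O)[C@H]1C(=C)CO[Si](C)(C)C(C)(C)C | intermediate
31 | 9α-angelate [(Z)-2-methylbut-2-enoate] of 30 | C=C[C@]1(C)[C@H](OC(=O)/C(C)=C\C)[C@H](O[Si](C)(C)C(C)(C)C)[C@@H](CC(OC)OC)[C@@H](OC(C)=O)[C@H]1C(=C)CO[Si](C)(C)C(C)(C)C | intermediate
32 | C12 aldehyde: 7β-(2-oxoethyl) analogue of 31 | C=C[C@]1(C)[C@H](OC(=O)/C(C)=C\C)[C@H](O[Si](C)(C)C(C)(C)C)[C@@H](CC=O)[C@@H](OC(C)=O)[C@H]1C(=C)CO[Si](C)(C)C(C)(C)C | intermediate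
33 | C11=C13 enal: 7β-(3-oxoprop-1-en-2-yl) analogue of 31 | C=C[C@]1(C)[C@H](OC(=O)/C(C)=C\C)[C@H](O[Si](C)(C)C(C)(C)C)[C@@H](C(=C)C=O)[C@@H](OC(C)=O)[C@H]1C(=C)CO[Si](C)(C)C(C)(C)C | intermediate
34 | trans-fused α-methylene lactol (C12 epimers) with 15-OH, 6β-OAc, 9α-OAng | C=C[C@]1(C)[C@H](OC(=O)/C(C)=C\C)[C@@H]2OC(O)C(=C)[C@H]2[C@@H](OC(C)=O)[C@H]1C(=C)CO | intermediate
35 | 6β-acetoxy-9α-(angeloyloxy)-15-oxoelema-1,3,11(13)-trien-12,8α-olide (CNP0252310.1) | C=C[C@]1(C)[C@H](OC(=O)/C(C)=C\C)[C@@H]2OC(=O)C(=C)[C@H]2[C@@H](OC(C)=O)[C@H]1C(=C)C=O | target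

**Step count and risks**

Total steps: 30. Longest linear sequence: 28 (steps 1–10 and 13–30; steps 11–12 form the side branch to 16).

Steps most likely to fail:

Step 21 (key radical cyclisation). The acyl radical may lose CO or be reduced to the aldehyde before the ring closes, or add to the C1=C2 vinyl group. The fallback sets out from 24 and returns at 27, closing the same C5–C6 bond by a polar, umpoled allylation. Acid 24 would be reduced through its isobutyl mixed carbonic anhydride with NaBH4 to the C6 primary alcohol F1, and Dess–Martin oxidation would give the C6 aldehyde F2. Pd(PPh3)4 and Et2Zn would then turn the allylic sulfone into an allylzinc that adds through C5 to the aldehyde in a chair-like transition state, and the cis hydroxy ester so formed should close to the cis-fused α-methylene lactone F3. Excess i-Bu2AlH would reduce F3 to diol 27.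

Step 5 (epoxide opening). The alkynyl group may be delivered to C9 instead of C10, or the Lewis acid may rearrange the epoxide. The fallback sets out from 4 and returns at 10 by an Ireland–Claisen rearrangement. Alcohol 4 would be esterified with (4-methoxybenzyloxy)acetic acid (DCC, DMAP) to the allyl glycolate F4. LiN(SiMe3)2/Me3SiCl at −78 °C should give the chelated (Z)-silyl ketene acetal, which rearranges through a chair on warming to the racemic syn acid F5 with the required relative configuration at C9 and C10. Crystallisation of its salt with an enantiopure amine such as 1-phenylethylamine (of the hand whose salt with the wanted acid crystallises) would give the (2S,3S)-acid F6, and LiAlH4 reduction would give 10.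

Step 17 (thia-Michael/Horner–Wadsworth–Emmons olefination). Olefination of the neopentyl aldehyde may be too slow, and thiolate may attack the imide. The fallback sets out from 21 and returns at 24 through a Baylis–Hillman-type adduct. [1-(Methoxycarbonyl)vinyl]diisobutylaluminium (from methyl propiolate, i-Bu2AlH and HMPA) would add to 21 to give the allylic alcohol F7 (C5 epimers), and Ac2O/DMAP would give its acetate F8. PhSO2Na in DMF would displace the acetate by SN2′ to give the (Z)-allylic sulfone imide F9 directly, and LiOH/H2O2 would cleave the auxiliary to give 24.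

Further compounds
F1 | step 21 | C6 primary alcohol (carboxyl of 24 reduced to CH2OH) | OC[C@H](CC(OC)OC)[C@@H](O[Si](C)(C)C(C)(C)C)[C@@H](OCc1ccc(OC)cc1)[C@](C)(/C=C(\CS(=O)(=O)c1ccccc1)C(=O)OC)C=C
F2 | step 21 | C6 aldehyde corresponding to 24 | O=C[C@H](CC(OC)OC)[C@@H](O[Si](C)(C)C(C)(C)C)[C@@H](OCc1ccc(OC)cc1)[C@](C)(/C=C(\CS(=O)(=O)c1ccccc1)C(=O)OC)C=C
F3 | step 21 | cis-fused α-methylene-γ-lactone between the 6β-oxygen and C15 (ring substituents as in 26) | C=C[C@]1(C)[C@H](OCc2ccc(OC)cc2)[C@H](O[Si](C)(C)C(C)(C)C)[C@@H](CC(OC)OC)[C@H]2OC(=O)C(=C)[C@@H]12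
F4 | step 5 | (E)-4-[(tert-butyldimethylsilyl)oxy]-3-methylbut-2-en-1-yl 2-[(4-methoxybenzyl)oxy]acetate | COc1ccc(COCC(=O)OC/C=C(\C)CO[Si](C)(C)C(C)(C)C)cc1
F5 | step 5 | racemic syn 2-[(4-methoxybenzyl)oxy]-3-{[(tert-butyldimethylsilyl)oxy]methyl}-3-methylpent-4-enoic acid (2S,3S and 2R,3R) | OC(=O)[C@@H](OCc1ccc(OC)cc1)[C@](C)(CO[Si](C)(C)C(C)(C)C)C=C.OC(=O)[C@H](OCc1ccc(OC)cc1)[C@@](C)(CO[Si](C)(C)C(C)(C)C)C=C
F6 | step 5 | (2S,3S)-2-[(4-methoxybenzyl)oxy]-3-{[(tert-butyldimethylsilyl)oxy]methyl}-3-methylpent-4-enoic acid | OC(=O)[C@@H](OCc1ccc(OC)cc1)[C@](C)(CO[Si](C)(C)C(C)(C)C)C=C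
F7 | step 17 | Baylis–Hillman-type C5 alcohol imide (C5 epimers) | O=C(N1[C@H](Cc2ccccc2)COC1=O)[C@H](CC(OC)OC)[C@@H](O[Si](C)(C)C(C)(C)C)[C@@H](OCc1ccc(OC)cc1)[C@](C)(C(O)C(=C)C(=O)OC)C=C
F8 | step 17 | C5 acetate of F7 | O=C(N1[C@H](Cc2ccccc2)COC1=O)[C@H](CC(OC)OC)[C@@H](O[Si](C)(C)C(C)(C)C)[C@@H](OCc1ccc(OC)cc1)[C@](C)(C(OC(C)=O)C(=C)C(=O)OC)C=C
F9 | step 17 | (Z)-2-(phenylsulfonylmethyl)enoate imide (sulfone analogue of 22) | O=C(N1[C@H](Cc2ccccc2)COC1=O)[C@H](CC(OC)OC)[C@@H](O[Si](C)(C)C(C)(C)C)[C@@H](OCc1ccc(OC)cc1)[C@](C)(/C=C(\CS(=O)(=O)c1ccccc1)C(=O)OC)C=C
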